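The earlier runs and the new flask are simulated on assumed constants, and the scatter is random.

**Elm's curve.** In the elm run, target starts at 0.219 /d as a fraction of the charge, judged by the first reading. It levels off at 11.5% by 1.67 d and still reads 11.5% at 4.00 d. Held straight, that slope meets the level at a knee τ of 0.525 d. Taking τ as the time over which capture goes on is an assumption, read from scattered numbers.

**The zero.** If both nucleophiles were captured alike and both products stayed as formed, target over other capture product would equal B/D, the ratio of first to second nucleophile. The apparent selectivity factor S is the measured ratio divided by B/D, taken on the target that stands at the reading, so that symmetric case sits at S = 1, the zero of the scale. The last readings of elm, maple, alder and birch give 3.11, 2.99, 3.18 and 3.31, with mean S = 3.15. The share of target is then S·B/(S·B + D). The two products cross at D = S·B, here 111 mM, which is higher than elm's charge and lower than maple's.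

the same everywhere: starting material 32 mM
- elm: first nucleophile 35.2 mM; second nucleophile 96 mM; run made earlier
- maple: first nucleophile 35.2 mM; second nucleophile 130 mM; run made earlier
- alder: first nucleophile 35.2 mM; second nucleophile 210 mM; run made earlier
- birch: first nucleophile 70 mM; second nucleophile 96 mM; run made earlier
- zeta: first nucleophile 35.2 mM (fed, over 2.5 d); second nucleophile 96.0 mM; all else is in the flask from the start; the feed brings no volume worth counting; time 4.0 d
- gamma: first nucleophile 35.2 mM; second nucleophile 96.0 mM (in portions, 4, over 2.5 d); first portion at the start, last at 2.5 d; time 4.0 d
- alpha: first nucleophile 35.2 mM; second nucleophile 96.0 mM (fed, over 2.5 d); all else is in the flask from the start; the feed brings no volume worth counting; time 4.0 d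
- beta: first nucleophile 35.2 mM; second nucleophile 96.0 mM; everything together at the start; time 4.0 d

- elm (time / d: target / %, other capture product / %): 0.333: 7.3, 3.6; 0.833: 10.7, 6.9; 1.67: 11.5, 7.2; 4.00: 11.5, 10.1
- maple (time / d: target / %, other capture product / %): 0.500: 9.4, 7.0; 1.25: 10.8, 10.2; 2.50: 11.8, 12.3; 4.00: 10.6, 13.1
- alder (time / d: target / %, other capture product / %): 0.500: 8.6, 10.0; 1.25: 10.4, 14.7; 2.50: 10.5, 18.4; 4.00: 9.8, 18.4
- birch (time / d: target / %, other capture product / %): 1.04: 17.7, 6.7; 2.08: 18.1, 7.4; 3.00: 17.1, 7.2; 4.00: 16.9, 7.0

(each reading ± 0.5 percentage points)

1. the flask that comes out highest in share of target in target plus other capture product, or "all alike" when all lie within 1.5 percentage points (zeta / gamma / alpha / beta / all alike)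
2. share of target in target plus other capture product at the end, zeta
3. share of target in target plus other capture product at the end, gamma
4. share of target in target plus other capture product at the end, alpha
5. share of target in target plus other capture product at the end, beta

- the numbers in the tables scatter by 0.5 percentage points (one standard deviation)

**Own reckoning.** Beta matches elm, so its share is 53.6%. The knee is shorter than the feed, so a steady feed has supplied, on average over capture, the charge times τ over the feed time. Zeta then sees B = 7.39 mM, which gives 19.5%. Alpha sees D = 20.1 mM, which gives 84.6%. In gamma, later portions count with their exponential weight in τ, so D = 30.1 mM, which gives 78.6%. Alpha stands higher than the others.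

**The forecast.** It names alpha, with 19% for zeta, 78% for gamma, 83% for alpha and 53% for beta, each slightly below this reckoning. Its ground: “Only the nucleophile levels during that early lifetime matter”.

**The flasks.** Zeta gives 26.3%, gamma 76.2%, alpha 80.5% and beta 53.7%, so alpha is higher than the others.

    starting material → intermediate (k = 9.20 × 10⁻⁴ /min)
    first nucleophile + intermediate → target (k = 0.860 /M/min)
    second nucleophile + intermediate → other capture product (k = 0.110 /M/min)
    intermediate → solvolysis product (k = 0.0670 /min)
    target ⇌ isomer of the product (K = 0.870, k = 6.50 × 10⁻⁴ /min)
    starting material + target → side product (k = 0.0150 /M/min)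

**Zeta's gap.** By S, zeta's share corresponds to an apparent average B of 10.9 mM during capture, more than the 7.39 mM reckoned. The starting material's mean life in the scheme, 0.755 d, is longer than the knee and shorter than the feed. A neighbour of zeta charged with 14 mM of first nucleophile scales that average to 4.34 mM, so S gives 12.4%. The computed neighbour gives 13.0%.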